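**Plan**

- **Cuts.** First the O–benzyl bond on the phenol of ring D. Then, in one stroke, two C(sp3)–C(sp3) bonds: C3–C4 of pyran ring C (O1, C2, C3, C4, C4a, C8a) and the CH2–CH2 bond of the bridge C8–CH2–CH2–C1'. Each is cut by putting an NH back between the two carbons. The resulting C–N bonds become C=N condensations, and O1–C2 becomes an ether bond.
- **Enabling feature.** C4 (on C4a of ring A) and both bridge carbons (on C8 of ring A and C1' of ring D) are benzylic on 2,4,6-trioxygenated benzene rings. A C–NH–C unit at either place can therefore be turned into an isodiazene that loses N2 and recombines. Ring C is carried as the seven-membered 2,3,4,5-tetrahydro-1,4-benzoxazepine (O1, C2, C3, N4, C5, C5a, C9a) and contracts to six atoms by deletion of N4.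
- **Symmetry.** C4a and C8 flank the O1-bearing C8a symmetrically, so both benzylic carbons come from the two equivalent formyl groups of 2-hydroxy-4,6-dimethoxybenzene-1,3-dicarbaldehyde. Ring D comes from the symmetric 3,5-dimethoxy-4-methylphenol. No C6/C8 or ortho/ortho' regiochemical question remains.
- **Forward order.** Ring D benzylamine; dialdehyde; ether bond O1–C2; seven-membered ring by intramolecular aza-Wittig reaction together with the bridge imine, both reduced in one flask. A double nitrogen deletion then closes ring C in its final size and joins the bridge, and debenzylation finishes the route.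
- **Stereochemistry.** The only stereocentre (C2, S) comes from commercial (S)-2-chloro-1-phenylethanol, is inverted once in the Mitsunobu step and is not touched afterwards. Its descriptor reads R while C3 carries nitrogen and S after the deletion, with no change in space.

Key step: step 9

Remark: CIP analysis of the given SMILES gives (2S) at C2. Flavan numbering is used for the target and 1,4-benzoxazepine numbering for the seven-membered-ring intermediates. The anomeric amide reagent is taken as purchasable.

**Step 1**
Reactants: 1 2,6-dimethoxytoluene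
Product: 3 3,5-dimethoxy-4-methylphenol, via aryl pinacol boronate 2 (not isolated)
Conditions: [Ir(OMe)(cod)]2 (cat.), dtbpy (cat.), B2pin2, THF, 80 °C; then Oxone, acetone/H2O, rt
Reagents that add atoms: bis(pinacolato)diboron CC1(C)OB(B2OC(C)(C)C(C)(C)O2)OC1(C)C (boron of 2 only); potassium peroxymonosulfate (Oxone) [K+].[O-]S(=O)(=O)OO
Why: Sterically governed iridium-catalysed aromatic C–H borylation should take the only ring C–H without an ortho substituent (C4, para to the methyl group), and oxidation of the C–B bond at the same position (one-pot C–H borylation/oxidation) should give the symmetric phenol.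

**Step 2**
Reactants: 3 3,5-dimethoxy-4-methylphenol
Product: 4 6-hydroxy-2,4-dimethoxy-3-methylbenzaldehyde
Conditions: MgCl2, Et3N, (CH2O)n, MeCN, reflux; aq HCl work-up
Reagents that add atoms: formaldehyde (as paraformaldehyde) C=O
Why: Casnati–Skattebøl ortho-formylation: the magnesium phenoxide delivers formaldehyde to an ortho carbon through a cyclic transition state and a second formaldehyde takes up hydride from the benzylic alkoxide; the two ortho positions of 3 are equivalent and the para position carries the methyl group, so only one aldehyde can form.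

**Step 3**
Reactants: 4 6-hydroxy-2,4-dimethoxy-3-methylbenzaldehyde
Product: 5 6-(benzyloxy)-2,4-dimethoxy-3-methylbenzaldehyde
Conditions: BnBr, K2CO3, DMF, 60 °C
Reagents that add atoms: benzyl bromide BrCc1ccccc1
Why: Williamson ether synthesis on the chelated phenol; the benzyl ether masks the ring D hydroxyl through the amine chemistry and the radical step and keeps it distinct from the two methyl ethers.

**Step 4**
Reactants: 5 6-(benzyloxy)-2,4-dimethoxy-3-methylbenzaldehyde
Product: 7 [6-(benzyloxy)-2,4-dimethoxy-3-methylphenyl]methanamine, via aldoxime 6 (not isolated)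
Conditions: NH2OH·HCl, NaOAc, EtOH, 60 °C; then Zn dust, AcOH, rt; basic work-up
Reagents that add atoms: hydroxylamine hydrochloride NO.Cl
Why: Oxime formation followed by dissolving-metal (Zn/AcOH) reduction of the C=N and N–O bonds is a standard aldehyde-to-primary-amine conversion that avoids over-alkylation and, unlike catalytic hydrogenation, leaves the benzyl ether in place.

**Step 5**
Reactants: 8 2-hydroxy-4,6-dimethoxybenzaldehyde
Product: 9 2-hydroxy-4,6-dimethoxybenzene-1,3-dicarbaldehyde
Conditions: Cl2CHOMe, TiCl4, CH2Cl2, 0 °C; then aq HCl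
Reagents that add atoms: dichloromethyl methyl ether COC(Cl)Cl; water O
Why: Rieche formylation of a titanium phenoxide: the metal bound to the phenolic oxygen directs the chloro(methoxy)methyl electrophile to the free ortho position C3, which is activated by all three oxygen substituents and is less hindered (between OH and OMe) than C5 (between two OMe).

**Step 6**
Reactants: 10 (S)-2-chloro-1-phenylethanol
Product: 11 (S)-2-azido-1-phenylethanol
Conditions: NaN3, NaI (cat.), DMF, 80 °C
Reagents that add atoms: sodium azide [Na+].[N-]=[N+]=[N-]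
Why: SN2 displacement of the primary chloride by azide; no bond at the carbinol carbon is touched, so the (S) configuration is kept.

**Step 7**
Reactants: 9 2-hydroxy-4,6-dimethoxybenzene-1,3-dicarbaldehyde; 11 (S)-2-azido-1-phenylethanol
Product: 12 2-[(1R)-2-azido-1-phenylethoxy]-4,6-dimethoxybenzene-1,3-dicarbaldehyde
Conditions: PPh3 (1.05 equiv), DIAD (betaine pre-formed at 0 °C), THF, 0 °C to rt
Reagents that add atoms: none
Why: Mitsunobu etherification: the acidic, doubly ortho-formylated phenol protonates the betaine readily and its phenoxide displaces the oxyphosphonium group by SN2 with inversion, while the electron-withdrawing β-azido group disfavours ionisation at the benzylic carbon; this sets the C2 configuration of the target.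

**Step 8**
Reactants: 12 2-[(1R)-2-azido-1-phenylethoxy]-4,6-dimethoxybenzene-1,3-dicarbaldehyde; 7 [6-(benzyloxy)-2,4-dimethoxy-3-methylphenyl]methanamine
Product: 16 1-[6-(benzyloxy)-2,4-dimethoxy-3-methylphenyl]-N-{[(2R)-6,8-dimethoxy-2-phenyl-2,3,4,5-tetrahydro-1,4-benzoxazepin-9-yl]methyl}methanamine, via iminophosphorane 13 (not isolated), via cyclic imine aldehyde 14 (not isolated), via bis-imine 15 (not isolated)
Conditions: PPh3, THF (0.02 M), rt to 50 °C; then 7, 4 Å MS, rt; then NaBH4, MeOH, 0 °C
Reagents that add atoms: none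
Why: Staudinger reaction and intramolecular aza-Wittig reaction close the seven-membered cyclic imine on either of the two equivalent ortho-formyl groups, the remaining aldehyde condenses with 7 (the only fully condensed combination of the two amines and two aldehydes), and borohydride reduction of both C=N bonds (reductive amination) should give the bis-secondary amine without touching C2.

**Step 9**
Reactants: 16 1-[6-(benzyloxy)-2,4-dimethoxy-3-methylphenyl]-N-{[(2R)-6,8-dimethoxy-2-phenyl-2,3,4,5-tetrahydro-1,4-benzoxazepin-9-yl]methyl}methanamine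
Product: 18 (2S)-8-{2-[6-(benzyloxy)-2,4-dimethoxy-3-methylphenyl]ethyl}-5,7-dimethoxy-2-phenyl-3,4-dihydro-2H-chromene, via bis-isodiazene 17 (not isolated)
Conditions: N-(benzyloxy)-N-(pivaloyloxy)-4-(trifluoromethyl)benzamide (3 equiv), degassed THF (0.05 M), 45 °C
Reagents that add atoms: none
Why: Each secondary nitrogen of 16 displaces pivalate at the electrophilic nitrogen of the anomeric amide, reductive elimination of benzyl 4-(trifluoromethyl)benzoate leaves an isodiazene (both sites drawn in 17), and this loses N2, starting with homolysis of its weaker benzylic C–N bond, to give a singlet radical pair that collapses to a C–C bond. The closest known reaction type is the nitrogen deletion of secondary amines with anomeric amides, established for dibenzylamines (giving bibenzyls) and for benzo-fused cyclic benzylic amines (giving the ring-contracted product). Ring C closes by intramolecular radical–radical recombination of the C4 benzylic radical (on C4a, stabilised by the ortho OMe, ortho O1 and para OMe of ring A) with the primary C3 radical, a 7 to 6 contraction in which the tether C2–O1–C8a–C4a keeps both centres in contact, while the bridge bond forms by in-cage recombination of two trioxygenated benzyl radicals. No new stereocentre is made: none of the four bonds at C2 is broken, so its configuration is carried over and only the descriptor changes from R to S because C3 loses its nitrogen. The step needs recombination to outrun β-scission of the C2–O1 bond from the C3 radical (styrene plus an o-quinone methide) and cage escape at the bridge; the singlet spin state, the tether, the moderate temperature and the dilution favour collapse, and the benzyl ether keeps the ring D phenol from donating a hydrogen atom or protonating the isodiazene. Both edits run under the same conditions, so one operation forms both C(sp3)–C(sp3) bonds of the target from a precursor assembled only by C=N condensations.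

**Step 10**
Reactants: 18 (2S)-8-{2-[6-(benzyloxy)-2,4-dimethoxy-3-methylphenyl]ethyl}-5,7-dimethoxy-2-phenyl-3,4-dihydro-2H-chromene
Product: 19 2-{2-[(2S)-5,7-dimethoxy-2-phenyl-3,4-dihydro-2H-chromen-8-yl]ethyl}-3,5-dimethoxy-4-methylphenol (target)
Conditions: H2 (1 atm), 10% Pd/C, EtOAc/MeOH, rt
Reagents that add atoms: none
Why: Catalytic hydrogenolysis of the aryl benzyl ether; under one atmosphere of hydrogen at room temperature the cyclic benzylic C2–O1 bond of flavans persists, so ring C and the stereocentre should stay intact.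

**Compound list**

1 | 2,6-dimethoxytoluene | COc1cccc(OC)c1C | starting material
2 | 2-(3,5-dimethoxy-4-methylphenyl)-4,4,5,5-tetramethyl-1,3,2-dioxaborolane | COc1cc(cc(OC)c1C)B1OC(C)(C)C(C)(C)O1 | intermediate
3 | 3,5-dimethoxy-4-methylphenol | COc1cc(O)cc(OC)c1C | intermediate
4 | 6-hydroxy-2,4-dimethoxy-3-methylbenzaldehyde | COc1cc(O)c(C=O)c(OC)c1C | intermediate
5 | 6-(benzyloxy)-2,4-dimethoxy-3-methylbenzaldehyde | COc1cc(OCc2ccccc2)c(C=O)c(OC)c1C | intermediate
6 | (E)-6-(benzyloxy)-2,4-dimethoxy-3-methylbenzaldehyde oxime | COc1cc(OCc2ccccc2)c(/C=N/O)c(OC)c1C | intermediate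
7 | [6-(benzyloxy)-2,4-dimethoxy-3-methylphenyl]methanamine | COc1cc(OCc2ccccc2)c(CN)c(OC)c1C | intermediate
8 | 2-hydroxy-4,6-dimethoxybenzaldehyde | COc1cc(O)c(C=O)c(OC)c1 | starting material
9 | 2-hydroxy-4,6-dimethoxybenzene-1,3-dicarbaldehyde | COc1cc(OC)c(C=O)c(O)c1C=O | intermediate
10 | (S)-2-chloro-1-phenylethanol | O[C@@H](c1ccccc1)CCl | starting material
11 | (S)-2-azido-1-phenylethanol | O[C@@H](c1ccccc1)CN=[N+]=[N-] | intermediate
12 | 2-[(1R)-2-azido-1-phenylethoxy]-4,6-dimethoxybenzene-1,3-dicarbaldehyde | COc1cc(OC)c(C=O)c(O[C@H](c2ccccc2)CN=[N+]=[N-])c1C=O | intermediate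
13 | 4,6-dimethoxy-2-{(1R)-1-phenyl-2-[(triphenyl-λ5-phosphanylidene)amino]ethoxy}benzene-1,3-dicarbaldehyde | COc1cc(OC)c(C=O)c(O[C@H](c2ccccc2)CN=P(c2ccccc2)(c2ccccc2)c2ccccc2)c1C=O | intermediate
14 | (2R)-6,8-dimethoxy-2-phenyl-2,3-dihydro-1,4-benzoxazepine-9-carbaldehyde | COc1cc(OC)c2c(c1C=O)O[C@H](c1ccccc1)CN=C2 | intermediate
15 | (E)-N-{[6-(benzyloxy)-2,4-dimethoxy-3-methylphenyl]methyl}-1-[(2R)-6,8-dimethoxy-2-phenyl-2,3-dihydro-1,4-benzoxazepin-9-yl]methanimine | COc1cc(OCc2ccccc2)c(C/N=C/c2c(OC)cc(OC)c3c2O[C@H](c2ccccc2)CN=C3)c(OC)c1C | intermediate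
16 | 1-[6-(benzyloxy)-2,4-dimethoxy-3-methylphenyl]-N-{[(2R)-6,8-dimethoxy-2-phenyl-2,3,4,5-tetrahydro-1,4-benzoxazepin-9-yl]methyl}methanamine | COc1cc(OCc2ccccc2)c(CNCc2c(OC)cc(OC)c3c2O[C@H](c2ccccc2)CNC3)c(OC)c1C | intermediate
17 | bis-isodiazene of 16 (1,1-diazene at ring N4 and at the bridge nitrogen, 2R) | COc1cc(OCc2ccccc2)c(C[N+](=[N-])Cc2c(OC)cc(OC)c3c2O[C@H](c2ccccc2)C[N+](=[N-])C3)c(OC)c1C | intermediate
18 | (2S)-8-{2-[6-(benzyloxy)-2,4-dimethoxy-3-methylphenyl]ethyl}-5,7-dimethoxy-2-phenyl-3,4-dihydro-2H-chromene | COc1cc(OCc2ccccc2)c(CCc2c(OC)cc(OC)c3c2O[C@H](c2ccccc2)CC3)c(OC)c1C | intermediate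
19 | 2-{2-[(2S)-5,7-dimethoxy-2-phenyl-3,4-dihydro-2H-chromen-8-yl]ethyl}-3,5-dimethoxy-4-methylphenol | COc1cc(O)c(CCc2c(OC)cc(OC)c3c2O[C@H](c2ccccc2)CC3)c(OC)c1C | target

**Total step count:** 10.
**Longest linear sequence:** 7 (steps 1, 2, 3, 4, 8, 9, 10).

**Steps most likely to fail**

**Step 9.**
- What may go wrong: β-scission of the C2–O1 bond in the C3-centred radical, which breaks up the ring and costs material and stereochemical integrity. Cage escape of the bridge radical pair or sluggish amination of the hindered bridge nitrogen may also occur.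
- Fallback: it sets out from 9 and 7 and comes back at 18. Ring C is built at its final size, and only the dibenzylamine is edited.
- Acid-catalysed condensation of 9 with acetophenone (HCl, AcOH/EtOAc) should give 8-formyl-5,7-dimethoxy-2-phenylchromenylium chloride F1.
- Hydride transfer from a Hantzsch ester to C4 should give 5,7-dimethoxy-2-phenyl-4H-chromene-8-carbaldehyde F2.
- Iridium–phosphinooxazoline-catalysed asymmetric hydrogenation of the C2=C3 enol ether bond, with the ligand enantiomer chosen for S, should give (2S)-5,7-dimethoxy-2-phenyl-3,4-dihydro-2H-chromene-8-carbaldehyde F3.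
- Reductive amination with 7 (NaBH(OAc)3) should give 1-[6-(benzyloxy)-2,4-dimethoxy-3-methylphenyl]-N-{[(2S)-5,7-dimethoxy-2-phenyl-3,4-dihydro-2H-chromen-8-yl]methyl}methanamine F4.
- A single nitrogen deletion with the same anomeric amide then leads to 18.

**Step 7.**
- What may go wrong: slow substitution by the hindered, weakly nucleophilic phenoxide, competing elimination at the β-azido alcohol, partial ionisation that erodes the enantiomeric purity, or consumption of the azide by the phosphine.
- Fallback: it sets out from 9 and comes back at 14. It uses a cyclic sulfamidate as the electrophile, so neither a phosphine nor an azide is present.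
- Commercial (S)-2-amino-1-phenylethanol is converted with Boc2O into tert-butyl N-[(2S)-2-hydroxy-2-phenylethyl]carbamate F5.
- SOCl2/imidazole/Et3N converts this into tert-butyl (5S)-5-phenyl-1,2,3-oxathiazolidine-3-carboxylate 2-oxide F6.
- RuCl3/NaIO4 oxidises it to tert-butyl (5S)-5-phenyl-1,2,3-oxathiazolidine-3-carboxylate 2,2-dioxide F7.
- The caesium phenoxide of 9 should open F7 at C5 by SN2 with inversion to give N-(tert-butoxycarbonyl)-N-[(2R)-2-(2,6-diformyl-3,5-dimethoxyphenoxy)-2-phenylethyl]sulfamic acid F8.
- Aqueous acid hydrolyses this to tert-butyl N-[(2R)-2-(2,6-diformyl-3,5-dimethoxyphenoxy)-2-phenylethyl]carbamate F9.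
- TFA sets free 2-[(1R)-2-amino-1-phenylethoxy]-4,6-dimethoxybenzene-1,3-dicarbaldehyde F10.
- On neutralisation F10 condenses with either ortho-formyl group to give 14. Step 8 then continues from the addition of 7.

**Step 5.**
- What may go wrong: attack at C5 instead of C3, Lewis-acid demethylation of the methoxy group next to the aldehyde, or low conversion of the titanium-chelated, deactivated ring.
- Fallback: it sets out from 8 and comes back at 9. The position is fixed by a sigmatropic shift rather than by electrophilic substitution.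
- Allylation (allyl bromide, K2CO3) should give 2-(allyloxy)-4,6-dimethoxybenzaldehyde F11.
- Aromatic Claisen rearrangement (N,N-diethylaniline, about 200 °C) can only reach the free ortho carbon and should give 2-hydroxy-4,6-dimethoxy-3-(prop-2-en-1-yl)benzaldehyde F12.
- Ruthenium hydride-catalysed alkene isomerisation should give 2-hydroxy-4,6-dimethoxy-3-[(E)-prop-1-en-1-yl]benzaldehyde F13.
- Lemieux–Johnson cleavage (OsO4 cat., NaIO4) then gives 9.

**Further compounds**

F1 | step 9 | 8-formyl-5,7-dimethoxy-2-phenylchromenylium chloride | COc1cc(OC)c2ccc([o+]c2c1C=O)-c1ccccc1.[Cl-]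
F2 | step 9 | 5,7-dimethoxy-2-phenyl-4H-chromene-8-carbaldehyde | COc1cc(OC)c2c(c1C=O)OC(c1ccccc1)=CC2
F3 | step 9 | (2S)-5,7-dimethoxy-2-phenyl-3,4-dihydro-2H-chromene-8-carbaldehyde | COc1cc(OC)c2c(c1C=O)O[C@H](c1ccccc1)CC2
F4 | step 9 | 1-[6-(benzyloxy)-2,4-dimethoxy-3-methylphenyl]-N-{[(2S)-5,7-dimethoxy-2-phenyl-3,4-dihydro-2H-chromen-8-yl]methyl}methanamine | COc1cc(OCc2ccccc2)c(CNCc2c(OC)cc(OC)c3c2O[C@H](c2ccccc2)CC3)c(OC)c1C
F5 | step 7 | tert-butyl N-[(2S)-2-hydroxy-2-phenylethyl]carbamate | O[C@@H](c1ccccc1)CNC(=O)OC(C)(C)C
F6 | step 7 | tert-butyl (5S)-5-phenyl-1,2,3-oxathiazolidine-3-carboxylate 2-oxide | O=S1O[C@@H](c2ccccc2)CN1C(=O)OC(C)(C)C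
F7 | step 7 | tert-butyl (5S)-5-phenyl-1,2,3-oxathiazolidine-3-carboxylate 2,2-dioxide | O=S1(=O)O[C@@H](c2ccccc2)CN1C(=O)OC(C)(C)C
F8 | step 7 | N-(tert-butoxycarbonyl)-N-[(2R)-2-(2,6-diformyl-3,5-dimethoxyphenoxy)-2-phenylethyl]sulfamic acid | COc1cc(OC)c(C=O)c(O[C@H](c2ccccc2)CN(C(=O)OC(C)(C)C)S(=O)(=O)O)c1C=O
F9 | step 7 | tert-butyl N-[(2R)-2-(2,6-diformyl-3,5-dimethoxyphenoxy)-2-phenylethyl]carbamate | COc1cc(OC)c(C=O)c(O[C@H](c2ccccc2)CNC(=O)OC(C)(C)C)c1C=O
F10 | step 7 | 2-[(1R)-2-amino-1-phenylethoxy]-4,6-dimethoxybenzene-1,3-dicarbaldehyde | COc1cc(OC)c(C=O)c(O[C@H](c2ccccc2)CN)c1C=O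
F11 | step 5 | 2-(allyloxy)-4,6-dimethoxybenzaldehyde | C=CCOc1cc(OC)cc(OC)c1C=O
F12 | step 5 | 2-hydroxy-4,6-dimethoxy-3-(prop-2-en-1-yl)benzaldehyde | C=CCc1c(OC)cc(OC)c(C=O)c1O
F13 | step 5 | 2-hydroxy-4,6-dimethoxy-3-[(E)-prop-1-en-1-yl]benzaldehyde | C/C=C/c1c(OC)cc(OC)c(C=O)c1O
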